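**Plan**

Retrosynthesis: the C5' carbinol is traced to a ketone, the two C–O bonds of the oxirane to oxygen transfer onto an (E)-alkene, the O7–C1' ether to a Mitsunobu union of a hydroxycoumarin with a C10 allylic alcohol, and the chain to C1'–C2', C3'–CH3 and C4'–C5' disconnections.
Enabling feature: the oxirane spans C2'–C3' of a chain whose C1' is the OCH2 group, C3' bears a methyl, C4' is a CH2, C5' is oxygenated and C6'=C7' is an isopropylidene alkene, so it is the epoxide of an (E)-geranyl-type aryl ether. With C5' as a ketone, C6'=C7' (enone) and C3=C4 of the pyranone ring (lactone) are electron-poor, and C2'=C3' is the only alkene that accepts electrophilic oxygen.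
Forward order: the chain is built linearly (propargylation, silylation, carboalumination–hydroxymethylation), the benzopyranone bicycle is made in one Pechmann step, the two are joined through O7, C5' is unmasked and oxidised, the oxirane ring is closed, and the ketone is reduced.
Stereochemistry: the (E) alkene comes from syn carboalumination, C2'(R) and C3'(R) from the D-fructose-derived dioxirane, and C5'(R) from an oxazaborolidine-catalysed reduction in the last step; C5' is carried racemic until then because it passes through the ketone.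

Key step: step 8

Remark: primed locants run along the side chain from the OCH2 carbon (C1') to the isopropylidene carbon (C7'); the choice of the (S)-oxazaborolidine in step 9 assumes that the 2-methylprop-1-enyl group acts as the larger ketone substituent, as alkenyl groups normally do.

**Route**

Step 1
Reactants: 1 3-methylbut-2-enal; 2 3-bromoprop-1-yne (propargyl bromide)
Product: 4 (±)-6-methylhept-5-en-1-yn-4-ol, via allenylzinc bromide 3 (not isolated)
Conditions: Zn dust, THF, 0 °C to rt; aq NH4Cl work-up
Reagents that add atoms: none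
Why: Barbier-type propargylation in which zinc inserts into 2 to give allenylzinc bromide 3, which adds 1,2 to the aldehyde of 1 with allylic transposition (SE2') to give the homopropargylic alcohol; the C5' carbinol forms racemic, which is acceptable because this centre is taken through the ketone in step 7 and set only in step 9.

Step 2
Reactants: 4 (±)-6-methylhept-5-en-1-yn-4-ol
Product: 5 (±)-tert-butyl(dimethyl)[(6-methylhept-5-en-1-yn-4-yl)oxy]silane
Conditions: TBSCl, imidazole, DMF, rt
Reagents that add atoms: tert-butyl(chloro)dimethylsilane, CC(C)(C)[Si](C)(C)Cl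
Why: Imidazole-promoted silylation of a secondary alcohol, which masks C5'–OH against Me3Al, n-BuLi and the Mitsunobu coupling and keeps C5' at the base-stable carbinol level until the ketone is needed.

Step 3
Reactants: 5 (±)-tert-butyl(dimethyl)[(6-methylhept-5-en-1-yn-4-yl)oxy]silane
Product: 8 (±)-(2E)-5-{[tert-butyl(dimethyl)silyl]oxy}-3,7-dimethylocta-2,6-dien-1-ol, via (E)-alkenyldimethylalane 6 (not isolated), via lithium alkenylaluminate 7 (not isolated)
Conditions: Me3Al, Cp2ZrCl2 (cat.), CH2Cl2, 0 °C to rt; volatiles removed; n-BuLi, THF–hexane, −78 °C; (CH2O)n, −78 °C to rt; aq KNaC4H4O6 work-up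
Reagents that add atoms: trimethylaluminium, C[Al](C)C; formaldehyde (from paraformaldehyde), C=O
Why: Negishi carboalumination, in which Cp2ZrCl2-catalysed syn addition of methyl–aluminium across the terminal alkyne puts the methyl on the internal carbon (C3') and aluminium on C2', and the derived aluminate is hydroxymethylated by formaldehyde with retention, so the C2'=C3' alkene is formed with (E) geometry.

Step 4
Reactants: 9 2-methoxybenzene-1,3-diol (2-methoxyresorcinol); 10 DL-malic acid
Product: 12 7-hydroxy-8-methoxy-2H-chromen-2-one, via 3-oxopropanoic acid 11 (not isolated)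
Conditions: conc. H2SO4, 110 °C; poured onto ice
Reagents that add atoms: none
Why: Pechmann coumarin synthesis, in which malic acid loses CO and water in hot H2SO4 to give 3-oxopropanoic acid 11, which alkylates the activated ring position ortho to one hydroxyl and para to the other and then lactonises; because 9 is symmetric only one coumarin can form, with the free hydroxyl at C7 and the methoxy at C8.

Step 5
Reactants: 8 (±)-(2E)-5-{[tert-butyl(dimethyl)silyl]oxy}-3,7-dimethylocta-2,6-dien-1-ol; 12 7-hydroxy-8-methoxy-2H-chromen-2-one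
Product: 13 (±)-7-{[(2E)-5-{[tert-butyl(dimethyl)silyl]oxy}-3,7-dimethylocta-2,6-dien-1-yl]oxy}-8-methoxy-2H-chromen-2-one
Conditions: PPh3, DIAD, THF, 0 °C to rt
Reagents that add atoms: none
Why: Mitsunobu etherification, in which the acidic 7-hydroxyl (a vinylogous carboxylic acid, pKa about 8) displaces the oxyphosphonium group at the primary allylic C1' by SN2, so the ether is formed without base and the (E) alkene and silyl ether are untouched.

Step 6
Reactants: 13 (±)-7-{[(2E)-5-{[tert-butyl(dimethyl)silyl]oxy}-3,7-dimethylocta-2,6-dien-1-yl]oxy}-8-methoxy-2H-chromen-2-one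
Product: 14 (±)-7-{[(2E)-5-hydroxy-3,7-dimethylocta-2,6-dien-1-yl]oxy}-8-methoxy-2H-chromen-2-one
Conditions: Bu4NF, THF, 0 °C
Reagents that add atoms: none
Why: Fluoride-induced cleavage of the secondary silyl ether, driven by Si–F bond formation, under conditions to which the aryl allyl ether, the lactone and both alkenes are inert.

Step 7
Reactants: 14 (±)-7-{[(2E)-5-hydroxy-3,7-dimethylocta-2,6-dien-1-yl]oxy}-8-methoxy-2H-chromen-2-one
Product: 15 7-{[(2E)-3,7-dimethyl-5-oxoocta-2,6-dien-1-yl]oxy}-8-methoxy-2H-chromen-2-one
Conditions: Dess–Martin periodinane (1,1,1-triacetoxy-1,1-dihydro-1,2-benziodoxol-3(1H)-one), NaHCO3, CH2Cl2, 0 °C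
Reagents that add atoms: none
Why: Dess–Martin oxidation of the secondary allylic alcohol under buffered, non-basic conditions gives the enone without moving the C2'=C3' alkene into conjugation, which is why the base-labile β,γ-unsaturated ketone is unveiled only at this point and by a neutral oxidant.

Step 8
Reactants: 15 7-{[(2E)-3,7-dimethyl-5-oxoocta-2,6-dien-1-yl]oxy}-8-methoxy-2H-chromen-2-one
Product: 16 8-methoxy-7-{[(2R,3R)-3-methyl-3-(4-methyl-2-oxopent-3-en-1-yl)oxiran-2-yl]methoxy}-2H-chromen-2-one
Conditions: 1,2:4,5-di-O-isopropylidene-β-D-erythro-2,3-hexodiulo-2,6-pyranose (D-fructose-derived Shi ketone, full equivalent added in portions), Oxone (2KHSO5·KHSO4·K2SO4), NaHCO3, aq Na2EDTA, MeCN, 0 °C, pH 7–8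
Reagents that add atoms: potassium peroxymonosulfate (KHSO5), [K+].[O-]S(=O)(=O)OO
Why: KHSO5 oxidises the fructose-derived ketone to its chiral dioxirane, which hands one oxygen atom to the C2'=C3' alkene of 15 in a single concerted step through a spiro transition state; this is the Shi asymmetric epoxidation of an (E)-trisubstituted alkene, used here in its bicarbonate-buffered near-neutral form. The oxirane closes by [2+1] oxygen-atom transfer with both C–O bonds made on the same face, so the (E) geometry of 15 is carried into the trans arrangement of C1' and C4' in 16. C2' and C3' are fixed together by the catalyst: the flat alkene meets the dioxirane oxygen spiro-fashion on the side away from the fused 4,5-acetonide, with only the C2' hydrogen passing the spiro ketal, which exposes the 2'Si,3'Re face and is the sense that gives (R,R)-epoxides from (E)-alkenes with the D-fructose-derived ketone. Site selectivity among three alkenes is needed and is electronic: C6'=C7' is conjugated to the C5' ketone and C3=C4 to the lactone carbonyl of the pyranone ring, so only C2'=C3' is electron-rich enough for the electrophilic dioxirane, although its allylic aryloxy group will make it slower than a plain trisubstituted alkene. Chemoselectivity against deprotonation at the doubly activated C4' (which would expel the coumarin-7-olate by vinylogous E1cB or, in the product, open the β,γ-epoxy ketone) is secured by working at pH 7–8 and 0 °C instead of the usual pH above 10, at the price of a full charge of ketone.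

Step 9
Reactants: 16 8-methoxy-7-{[(2R,3R)-3-methyl-3-(4-methyl-2-oxopent-3-en-1-yl)oxiran-2-yl]methoxy}-2H-chromen-2-one
Product: 17 7-{[(2R,3R)-3-[(2R)-2-hydroxy-4-methylpent-3-en-1-yl]-3-methyloxiran-2-yl]methoxy}-8-methoxy-2H-chromen-2-one
Conditions: (S)-2-methyl-CBS-oxazaborolidine [(S)-1-methyl-3,3-diphenyltetrahydro-1H,3H-pyrrolo[1,2-c][1,3,2]oxazaborole] (cat.), catecholborane, toluene, −78 °C; MeOH, then pH 7 buffer
Reagents that add atoms: none
Why: Corey–Bakshi–Shibata reduction, in which the ketone binds the ring boron of the (S)-oxazaborolidine anti to its larger (alkenyl) substituent and catecholborane held on the adjacent nitrogen delivers hydride intramolecularly to one carbonyl face, giving the (5'R)-carbinol under reagent control; 1,2-reduction is favoured at −78 °C, and the oxirane, lactone and aryl ether should not react with catecholborane at this temperature.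

**Compound list**

1 | 3-methylbut-2-enal | CC(C)=CC=O | starting material
2 | 3-bromoprop-1-yne | BrCC#C | starting material
3 | allenylzinc bromide | C=C=C[Zn]Br | intermediate (not isolated)
4 | (±)-6-methylhept-5-en-1-yn-4-ol | C#CCC(O)C=C(C)C | intermediate
5 | (±)-tert-butyl(dimethyl)[(6-methylhept-5-en-1-yn-4-yl)oxy]silane | C#CCC(O[Si](C)(C)C(C)(C)C)C=C(C)C | intermediate
6 | (±)-[(1E)-4-{[tert-butyl(dimethyl)silyl]oxy}-2,6-dimethylhepta-1,5-dien-1-yl]dimethylalane | C[Al](C)/C=C(\C)CC(O[Si](C)(C)C(C)(C)C)C=C(C)C | intermediate (not isolated)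
7 | lithium (±)-butyl[(1E)-4-{[tert-butyl(dimethyl)silyl]oxy}-2,6-dimethylhepta-1,5-dien-1-yl]dimethylaluminate | [Li+].CCCC[Al-](C)(C)/C=C(\C)CC(O[Si](C)(C)C(C)(C)C)C=C(C)C | intermediate (not isolated)
8 | (±)-(2E)-5-{[tert-butyl(dimethyl)silyl]oxy}-3,7-dimethylocta-2,6-dien-1-ol | OC/C=C(\C)CC(O[Si](C)(C)C(C)(C)C)C=C(C)C | intermediate
9 | 2-methoxybenzene-1,3-diol | COc1c(O)cccc1O | starting material
10 | DL-malic acid (2-hydroxybutanedioic acid) | OC(CC(O)=O)C(O)=O | starting material
11 | 3-oxopropanoic acid | O=CCC(O)=O | intermediate (not isolated)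
12 | 7-hydroxy-8-methoxy-2H-chromen-2-one | COc1c(O)ccc2ccc(=O)oc12 | intermediate
13 | (±)-7-{[(2E)-5-{[tert-butyl(dimethyl)silyl]oxy}-3,7-dimethylocta-2,6-dien-1-yl]oxy}-8-methoxy-2H-chromen-2-one | COc1c(OC/C=C(\C)CC(O[Si](C)(C)C(C)(C)C)C=C(C)C)ccc2ccc(=O)oc12 | intermediate
14 | (±)-7-{[(2E)-5-hydroxy-3,7-dimethylocta-2,6-dien-1-yl]oxy}-8-methoxy-2H-chromen-2-one | COc1c(OC/C=C(\C)CC(O)C=C(C)C)ccc2ccc(=O)oc12 | intermediate
15 | 7-{[(2E)-3,7-dimethyl-5-oxoocta-2,6-dien-1-yl]oxy}-8-methoxy-2H-chromen-2-one | COc1c(OC/C=C(\C)CC(=O)C=C(C)C)ccc2ccc(=O)oc12 | intermediate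
16 | 8-methoxy-7-{[(2R,3R)-3-methyl-3-(4-methyl-2-oxopent-3-en-1-yl)oxiran-2-yl]methoxy}-2H-chromen-2-one | COc1c(OC[C@H]2O[C@]2(C)CC(=O)C=C(C)C)ccc2ccc(=O)oc12 | intermediate
17 | 7-{[(2R,3R)-3-[(2R)-2-hydroxy-4-methylpent-3-en-1-yl]-3-methyloxiran-2-yl]methoxy}-8-methoxy-2H-chromen-2-one | COc1c(OC[C@H]2O[C@]2(C)C[C@@H](O)C=C(C)C)ccc2ccc(=O)oc12 | target

**Count and risks**

Total step count: 9. Longest linear sequence: 8 steps (steps 1, 2, 3, 5, 6, 7, 8, 9); step 4 is a one-step branch.

Steps most likely to fail:

Step 8. Oxygen transfer to an alkene slowed by its allylic aryloxy group competes with base-mediated decomposition of the substrate, so slow conversion, loss of the coumarin-7-olate through C4' deprotonation, or insufficient face selectivity may result. The fallback sets out from 8 and rejoins the route at 16: the oxirane would be installed before etherification, where the free allylic hydroxyl directs the oxidant. Sharpless asymmetric epoxidation of 8 (Ti(OiPr)4, D-(−)-diethyl tartrate, t-BuOOH, 4 Å sieves, CH2Cl2, −20 °C) should give the (2R,3R)-epoxy alcohol F1, the C6'=C7' alkene of the allylic silyl ether being ignored by the titanium–tartrate system. Mitsunobu coupling of F1 with 12 (PPh3, DIAD) gives the epoxy silyl ether F2, Bu4NF gives the epoxy carbinol F3 as its two C5' epimers, and Dess–Martin oxidation converges on 16.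

Step 9. Facial discrimination may be poor, because the ketone is flanked by a β,β-disubstituted alkenyl group and a β-branched CH2 group of comparable bulk, and the Lewis-acidic boron may engage the oxirane. The fallback sets out from 16 and comes back at 17: Luche reduction (NaBH4, CeCl3·7H2O, MeOH, −40 °C) gives both C5' epimers, which are diastereomers and should be separable by chromatography. Compound 17 is taken directly, and the (5'S)-epimer F4 is inverted by Mitsunobu esterification with 4-nitrobenzoic acid (PPh3, DIAD) to the (5'R)-4-nitrobenzoate F5, whose methanolysis (K2CO3, MeOH, 0 °C) gives 17.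

Step 3. The Lewis-acidic Me3Al/Cp2ZrCl2 medium may ionise the allylic silyl ether, or methyl delivery to the alkyne may not be fully regioselective. The fallback sets out from 1 and rejoins at 8 by a vinylogous Mukaiyama aldol route. Methyl 3-methylbut-2-enoate is converted with LiN(iPr)2 and Me3SiCl into the silyl dienolate F6. Its γ-carbon adds to 1 (BF3·OEt2, CH2Cl2, −78 °C) to give the (2E)-hydroxy enoate F7; any (Z)-isomer lactonises and is removed. Silylation (TBSCl, imidazole) gives the silyloxy ester F8, and i-Bu2AlH (CH2Cl2, −78 °C) returns 8.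

**Further compounds**

F1 | step 8 | [(2R,3R)-3-{2-[tert-butyl(dimethyl)silyl]oxy-4-methylpent-3-en-1-yl}-3-methyloxiran-2-yl]methanol (both C5' epimers) | OC[C@H]1O[C@]1(C)CC(O[Si](C)(C)C(C)(C)C)C=C(C)C
F2 | step 8 | 7-{[(2R,3R)-3-{2-[tert-butyl(dimethyl)silyl]oxy-4-methylpent-3-en-1-yl}-3-methyloxiran-2-yl]methoxy}-8-methoxy-2H-chromen-2-one (both C5' epimers) | COc1c(OC[C@H]2O[C@]2(C)CC(O[Si](C)(C)C(C)(C)C)C=C(C)C)ccc2ccc(=O)oc12
F3 | step 8 | 7-{[(2R,3R)-3-(2-hydroxy-4-methylpent-3-en-1-yl)-3-methyloxiran-2-yl]methoxy}-8-methoxy-2H-chromen-2-one (both C5' epimers) | COc1c(OC[C@H]2O[C@]2(C)CC(O)C=C(C)C)ccc2ccc(=O)oc12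
F4 | step 9 | 7-{[(2R,3R)-3-[(2S)-2-hydroxy-4-methylpent-3-en-1-yl]-3-methyloxiran-2-yl]methoxy}-8-methoxy-2H-chromen-2-one | COc1c(OC[C@H]2O[C@]2(C)C[C@H](O)C=C(C)C)ccc2ccc(=O)oc12
F5 | step 9 | (2R)-1-[(2R,3R)-3-{[(8-methoxy-2-oxo-2H-chromen-7-yl)oxy]methyl}-2-methyloxiran-2-yl]-4-methylpent-3-en-2-yl 4-nitrobenzoate | COc1c(OC[C@H]2O[C@]2(C)C[C@@H](OC(=O)c3ccc(cc3)[N+](=O)[O-])C=C(C)C)ccc2ccc(=O)oc12
F6 | step 3 | 1-methoxy-3-methyl-1-(trimethylsilyloxy)buta-1,3-diene | COC(O[Si](C)(C)C)=CC(C)=C
F7 | step 3 | methyl (±)-(2E)-5-hydroxy-3,7-dimethylocta-2,6-dienoate | COC(=O)/C=C(\C)CC(O)C=C(C)C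
F8 | step 3 | methyl (±)-(2E)-5-{[tert-butyl(dimethyl)silyl]oxy}-3,7-dimethylocta-2,6-dienoate | COC(=O)/C=C(\C)CC(O[Si](C)(C)C(C)(C)C)C=C(C)C
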